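The target is the aldol self-condensation dimer of one amino aldehyde, so both all-cis piperidine rings (N1, C2 methyl, C3 hydroxyl, C6 chain) come from one monomer. Each ring is cut into the N1=C6 unit, an Ellman sulfinimine of erucyl aldehyde whose Z-alkene masks the chain aldehyde, and the C2–C5 unit, an acyclic Grignard reagent with the carbanion at C5 and a secondary chloride at C2. In one pot the Grignard reagent adds to C6 under sulfinyl control (C5–C6 bond, C6 set) and the sulfinamide nitrogen then displaces the chloride with inversion (N1–C2 bond, C2 set), closing the ring.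

Key step: step 6

Remark on the chemistry: both rings are read as (2S,3S,6R) all-cis and the enal as E; allyl methoxymethyl ether, (+)-Ipc2BOMe (from (−)-α-pinene), 9-BBN, erucyl alcohol and (R)-tert-butanesulfinamide are taken as purchased materials.

Step 1
Reactants: 1 allyl methoxymethyl ether; 2 acetaldehyde
Product: 4 (2S,3S)-3-(methoxymethoxy)pent-4-en-2-ol, via Z-alkoxyallyl diisopinocampheylborane 3 (not isolated)
Conditions: 1, s-BuLi, THF, −78 °C; (+)-Ipc2BOMe; BF3·OEt2; then 2, −78 °C; then NaOH, H2O2, 0 → 23 °C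
Reagents that add atoms: none
Why: Brown alkoxyallylboration: the Z-γ-alkoxyallylborane reacts through a closed Zimmerman–Traxler chair, so the Z geometry should give the syn diol monoether and the isopinocampheyl groups derived from (−)-α-pinene should select the aldehyde face that leads to (2S,3S).

Step 2
Reactants: 4 (2S,3S)-3-(methoxymethoxy)pent-4-en-2-ol
Product: 5 (3S,4R)-4-chloro-3-(methoxymethoxy)pent-1-ene
Conditions: PPh3, CCl4, reflux
Reagents that add atoms: carbon tetrachloride, ClC(Cl)(Cl)Cl
Why: Appel reaction: chloride displaces the alkoxyphosphonium group by SN2 with inversion, so the (S)-carbinol should give the (R)-chloride, as in chlorinations of sugar secondary alcohols, while acetal and alkene stay untouched under neutral conditions.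

Step 3
Reactants: 5 (3S,4R)-4-chloro-3-(methoxymethoxy)pent-1-ene
Product: 7 (3S,4R)-4-chloro-1-iodo-3-(methoxymethoxy)pentane, via B-alkyl-9-BBN 6 (not isolated)
Conditions: 9-BBN, THF, 0 → 23 °C; then NaOMe, MeOH, I2, 0 °C
Reagents that add atoms: iodine, II
Why: Brown hydroboration–iodination: 9-BBN places boron on the terminal carbon and methoxide-induced iodinolysis cleaves the primary B–C bond, so the terminal alkene should become the primary iodide without touching either stereocenter.

Step 4
Reactants: 8 (Z)-docos-13-en-1-ol (erucyl alcohol)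
Product: 9 (Z)-docos-13-enal
Conditions: TEMPO (10 mol%), PhI(OAc)2, CH2Cl2, 23 °C
Reagents that add atoms: none
Why: TEMPO/PhI(OAc)2 oxidation of a primary alcohol should stop at the aldehyde and leave the Z-alkene untouched.

Step 5
Reactants: 9 (Z)-docos-13-enal; 10 (R)-2-methylpropane-2-sulfinamide
Product: 11 (R)-N-[(1E,13Z)-docos-13-en-1-ylidene]-2-methylpropane-2-sulfinamide
Conditions: CuSO4, CH2Cl2, 23 °C
Reagents that add atoms: none
Why: Ellman condensation: CuSO4 activates the aldehyde and binds the water, so the E-configured N-sulfinyl aldimine should form without loss of configuration at sulfur.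

Step 6
Reactants: 7 (3S,4R)-4-chloro-1-iodo-3-(methoxymethoxy)pentane; 11 (R)-N-[(1E,13Z)-docos-13-en-1-ylidene]-2-methylpropane-2-sulfinamide
Product: 14 (2S,3S,6R)-1-[(R)-tert-butylsulfinyl]-6-[(12Z)-henicos-12-en-1-yl]-3-(methoxymethoxy)-2-methylpiperidine, via chloroalkyl Grignard reagent 12 (not isolated), via acyclic magnesium sulfinamide 13 (not isolated)
Conditions: 7, Mg, Et2O, 23 °C; then 11, toluene, −78 → −40 °C; then t-BuOK, THF/DMPU, 0 → 50 °C
Reagents that add atoms: none
Why: Mg inserts into the primary C–I bond of 7 while the secondary C–Cl bond stays intact, and Grignard reagent 12 adds to sulfinimine 11 through the Ellman six-membered chair in which Mg is bound to the sulfinyl oxygen, which forms C5–C6; the metalated nitrogen of 13, exchanged to its potassium salt, then displaces the secondary chloride, which forms N1–C2. The closest known reaction type is the one-pot Grignard addition to an N-tert-butanesulfinyl imine followed by intramolecular N-alkylation by a tethered alkyl chloride (a formal [4+2] annulation used for 2-substituted pyrrolidines and piperidines), here applied to a secondary chloride. The ring closes in the 6-exo-tet mode. C6 should be set as R by the (R)-sulfinyl group (attack on the Si face of the E-aldimine in the non-coordinating solvent), C2 as S by SN2 inversion of the (R)-chloride, and C3 is carried unchanged from 4, which together give the all-cis ring. The step needs substitution at nitrogen to outrun E2 loss of HCl and iodide exchange at C2; the intramolecular six-membered closure by the potassium sulfinamide in THF/DMPU and only a slight excess of t-BuOK are meant to secure this.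

Step 7
Reactants: 14 (2S,3S,6R)-1-[(R)-tert-butylsulfinyl]-6-[(12Z)-henicos-12-en-1-yl]-3-(methoxymethoxy)-2-methylpiperidine
Product: 15 12-[(2R,5S,6S)-1-[(R)-tert-butylsulfinyl]-5-(methoxymethoxy)-6-methylpiperidin-2-yl]dodecanal
Conditions: O3, CH2Cl2, −78 °C (Sudan Red 7B end point); then PPh3, −78 → 23 °C
Reagents that add atoms: ozone, [O-][O+]=O
Why: Ozonolysis with reductive work-up: the cis-alkene should take up ozone far faster than the sulfinamide sulfur, which like a sulfoxide reacts slowly, and titration to the dye end point avoids excess ozone.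

Step 8
Reactants: 15 12-[(2R,5S,6S)-1-[(R)-tert-butylsulfinyl]-5-(methoxymethoxy)-6-methylpiperidin-2-yl]dodecanal (two molecules)
Product: 16 (2E)-14-[(2R,5S,6S)-1-[(R)-tert-butylsulfinyl]-5-(methoxymethoxy)-6-methylpiperidin-2-yl]-2-{10-[(2R,5S,6S)-1-[(R)-tert-butylsulfinyl]-5-(methoxymethoxy)-6-methylpiperidin-2-yl]decyl}tetradec-2-enal
Conditions: pyrrolidine (20 mol%), PhCO2H (20 mol%), toluene, 50 °C
Reagents that add atoms: none
Why: Amine-catalysed aldol self-condensation: the pyrrolidine enamine of one molecule adds to the iminium ion of a second and elimination should give the 2-alkylalk-2-enal with the thermodynamically preferred E geometry, while the sulfinamides and acetals are inert to the weak acid.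

Step 9
Reactants: 16 the bis-sulfinyl bis-MOM enal
Product: 18 (2E)-14-[(2R,5S,6S)-5-hydroxy-6-methylpiperidin-2-yl]-2-{10-[(2R,5S,6S)-5-hydroxy-6-methylpiperidin-2-yl]decyl}tetradec-2-enal (CNP0177491.1), via enal dimethyl acetal dihydrochloride 17 (not isolated)
Conditions: HCl (3 M in MeOH), 45 °C; then 1 M aq. HCl, THF, 23 °C; then aq. K2CO3, CH2Cl2
Reagents that add atoms: none
Why: Acid cleavage of the sulfinamide N–S bonds and of the MOM acetals in methanol, where formaldehyde is trapped as dimethoxymethane and the enal is held as its dimethyl acetal until aqueous acid returns it, should free both amines and both alcohols without touching a stereocenter.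

Compound list
1 | allyl methoxymethyl ether | C=CCOCOC | starting material
2 | acetaldehyde | CC=O | starting material
3 | (Z)-[3-(methoxymethoxy)allyl]di-(+)-isopinocampheylborane | COCO/C=C\CB([C@H]1C[C@H]2C[C@@H]([C@@H]1C)C2(C)C)[C@H]3C[C@H]4C[C@@H]([C@@H]3C)C4(C)C | intermediate
4 | (2S,3S)-3-(methoxymethoxy)pent-4-en-2-ol | C[C@H](O)[C@@H](OCOC)C=C | intermediate
5 | (3S,4R)-4-chloro-3-(methoxymethoxy)pent-1-ene | C[C@@H](Cl)[C@@H](OCOC)C=C | intermediate
6 | 9-[(3S,4R)-4-chloro-3-(methoxymethoxy)pentyl]-9-borabicyclo[3.3.1]nonane | C[C@@H](Cl)[C@@H](OCOC)CCB1C2CCCC1CCC2 | intermediate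
7 | (3S,4R)-4-chloro-1-iodo-3-(methoxymethoxy)pentane | C[C@@H](Cl)[C@@H](OCOC)CCI | intermediate
8 | (Z)-docos-13-en-1-ol | CCCCCCCC/C=C\CCCCCCCCCCCCO | starting material
9 | (Z)-docos-13-enal | CCCCCCCC/C=C\CCCCCCCCCCCC=O | intermediate
10 | (R)-2-methylpropane-2-sulfinamide | CC(C)(C)[S@@](=O)N | starting material
11 | (R)-N-[(1E,13Z)-docos-13-en-1-ylidene]-2-methylpropane-2-sulfinamide | CC(C)(C)[S@@](=O)/N=C/CCCCCCCCCCC/C=C\CCCCCCCC | intermediate
12 | [(3S,4R)-4-chloro-3-(methoxymethoxy)pentyl]magnesium iodide | C[C@@H](Cl)[C@@H](OCOC)CC[Mg]I | intermediate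
13 | iodomagnesium salt of (R)-N-[(2R,3S,6R,18Z)-2-chloro-3-(methoxymethoxy)heptacos-18-en-6-yl]-2-methylpropane-2-sulfinamide | C[C@@H](Cl)[C@@H](OCOC)CC[C@@H](CCCCCCCCCCC/C=C\CCCCCCCC)N([Mg]I)[S@](=O)C(C)(C)C | intermediate
14 | (2S,3S,6R)-1-[(R)-tert-butylsulfinyl]-6-[(12Z)-henicos-12-en-1-yl]-3-(methoxymethoxy)-2-methylpiperidine | C[C@@H]1N([S@](=O)C(C)(C)C)[C@H](CCCCCCCCCCC/C=C\CCCCCCCC)CC[C@@H]1OCOC | intermediate
15 | 12-[(2R,5S,6S)-1-[(R)-tert-butylsulfinyl]-5-(methoxymethoxy)-6-methylpiperidin-2-yl]dodecanal | C[C@@H]1N([S@](=O)C(C)(C)C)[C@H](CCCCCCCCCCCC=O)CC[C@@H]1OCOC | intermediate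
16 | (2E)-14-[(2R,5S,6S)-1-[(R)-tert-butylsulfinyl]-5-(methoxymethoxy)-6-methylpiperidin-2-yl]-2-{10-[(2R,5S,6S)-1-[(R)-tert-butylsulfinyl]-5-(methoxymethoxy)-6-methylpiperidin-2-yl]decyl}tetradec-2-enal | C[C@@H]1N([S@](=O)C(C)(C)C)[C@H](CCCCCCCCCCC/C=C(/C=O)CCCCCCCCCC[C@@H]2CC[C@H](OCOC)[C@H](C)N2[S@](=O)C(C)(C)C)CC[C@@H]1OCOC | intermediate
17 | dimethyl acetal of 18 as dihydrochloride | C[C@@H]1N[C@H](CCCCCCCCCCC/C=C(/C(OC)OC)CCCCCCCCCC[C@@H]2CC[C@H](O)[C@H](C)N2)CC[C@@H]1O.Cl.Cl | intermediate
18 | (2E)-14-[(2R,5S,6S)-5-hydroxy-6-methylpiperidin-2-yl]-2-{10-[(2R,5S,6S)-5-hydroxy-6-methylpiperidin-2-yl]decyl}tetradec-2-enal (CNP0177491.1) | C[C@@H]1N[C@H](CCCCCCCCCCC/C=C(/C=O)CCCCCCCCCC[C@@H]2CC[C@H](O)[C@H](C)N2)CC[C@@H]1O | target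

Total step count: 9. Longest linear sequence: 7 steps (1, 2, 3, 6, 7, 8, 9).

Steps most likely to fail

Step 6. Ring closure at the hindered secondary chloride may be slower than E2 loss of HCl, or iodide exchange at C2 may precede it and erode the C2 configuration. The fallback sets out from 7 and 11 and comes back at 18. The Grignard addition is run alone and quenched with aqueous NH4Cl to give (R)-N-[(2R,3S,6R,18Z)-2-chloro-3-(methoxymethoxy)heptacos-18-en-6-yl]-2-methylpropane-2-sulfinamide F1. HCl in MeOH removes the sulfinyl and MOM groups to give (2R,3S,6R,18Z)-6-amino-2-chloroheptacos-18-en-3-ol hydrochloride F2. Heating with K2CO3 in MeCN lets the free primary amine close the ring by SN2 with inversion to give (2S,3S,6R)-6-[(12Z)-henicos-12-en-1-yl]-2-methylpiperidin-3-ol F3. Boc2O gives tert-butyl (2S,3S,6R)-6-[(12Z)-henicos-12-en-1-yl]-3-hydroxy-2-methylpiperidine-1-carboxylate F4. Ozonolysis (O3, then PPh3) gives tert-butyl (2S,3S,6R)-3-hydroxy-2-methyl-6-(12-oxododecyl)piperidine-1-carboxylate F5. Condensation with pyrrolidine/PhCO2H gives the bis-carbamate of 18 F6, and TFA in CH2Cl2 followed by aqueous K2CO3 gives 18.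

Step 2. Substitution at the β-alkoxy secondary carbinol may give way to elimination toward the 2-alkoxydiene, to participation of the acetal oxygen, or to incomplete inversion. The fallback takes the C–Cl stereocenter from the chiral pool instead of making it by substitution: it replaces steps 1 and 2, sets out from commercial methyl (R)-2-chloropropanoate F7 in place of compounds 1, 2 and 4, and comes back at 5. Reduction with i-Bu2AlH in CH2Cl2 at −78 °C gives (R)-2-chloropropanal F8, which is used cold without isolation. Vinylmagnesium bromide (CH2=CHMgBr) adds under Cornforth control to give mainly the anti chlorohydrin (3S,4R)-4-chloropent-1-en-3-ol F9, which is separated from its diastereomer. MOMCl and i-Pr2NEt then give 5.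

Step 8. The self-condensation may run on to trimers or stall because the product enal competes for the amine catalyst. The fallback is a directed aldol condensation through a metalated imine; it sets out from 15 and comes back at 16. Cyclohexylamine converts one equivalent of 15 into the N-cyclohexyl imine of 15 F10. LiN(i-Pr)2 in THF at −78 °C gives the aza-enolate, which adds to a second equivalent of 15 to give the β-hydroxy imine adduct F11. Aqueous oxalic acid then hydrolyses the imine and dehydrates the aldol to give 16.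

Further compounds
F1 | step 6 | (R)-N-[(2R,3S,6R,18Z)-2-chloro-3-(methoxymethoxy)heptacos-18-en-6-yl]-2-methylpropane-2-sulfinamide | C[C@@H](Cl)[C@@H](OCOC)CC[C@@H](CCCCCCCCCCC/C=C\CCCCCCCC)N[S@](=O)C(C)(C)C
F2 | step 6 | (2R,3S,6R,18Z)-6-amino-2-chloroheptacos-18-en-3-ol hydrochloride | C[C@@H](Cl)[C@@H](O)CC[C@@H](CCCCCCCCCCC/C=C\CCCCCCCC)N.Cl
F3 | step 6 | (2S,3S,6R)-6-[(12Z)-henicos-12-en-1-yl]-2-methylpiperidin-3-ol | C[C@@H]1N[C@H](CCCCCCCCCCC/C=C\CCCCCCCC)CC[C@@H]1O
F4 | step 6 | tert-butyl (2S,3S,6R)-6-[(12Z)-henicos-12-en-1-yl]-3-hydroxy-2-methylpiperidine-1-carboxylate | C[C@@H]1N(C(=O)OC(C)(C)C)[C@H](CCCCCCCCCCC/C=C\CCCCCCCC)CC[C@@H]1O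
F5 | step 6 | tert-butyl (2S,3S,6R)-3-hydroxy-2-methyl-6-(12-oxododecyl)piperidine-1-carboxylate | C[C@@H]1N(C(=O)OC(C)(C)C)[C@H](CCCCCCCCCCCC=O)CC[C@@H]1O
F6 | step 6 | bis(tert-butyl carbamate) of 18 | C[C@@H]1N(C(=O)OC(C)(C)C)[C@H](CCCCCCCCCCC/C=C(/C=O)CCCCCCCCCC[C@@H]2CC[C@H](O)[C@H](C)N2C(=O)OC(C)(C)C)CC[C@@H]1O
F7 | step 2 | methyl (R)-2-chloropropanoate | C[C@@H](Cl)C(=O)OC
F8 | step 2 | (R)-2-chloropropanal | C[C@@H](Cl)C=O
F9 | step 2 | (3S,4R)-4-chloropent-1-en-3-ol | C[C@@H](Cl)[C@@H](O)C=C
F10 | step 8 | N-cyclohexyl imine of 15 | C[C@@H]1N([S@](=O)C(C)(C)C)[C@H](CCCCCCCCCCC/C=N/C2CCCCC2)CC[C@@H]1OCOC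
F11 | step 8 | β-hydroxy imine adduct of lithiated F10 and 15 | C[C@@H]1N([S@](=O)C(C)(C)C)[C@H](CCCCCCCCCCCC(O)C(/C=N/C2CCCCC2)CCCCCCCCCC[C@@H]3CC[C@H](OCOC)[C@H](C)N3[S@](=O)C(C)(C)C)CC[C@@H]1OCOC
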